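**Retrosynthetic overview**
1. The strategy rests on the only stereocentre, C5 of the 2(5H)-furanone ring (O1, C2=O, C3H=C4(CH2OH), C5H). It is a γ C–H carbon between O1, the C3=C4 enoate and the allylic chain CH2, so it can be flattened into an aromatic 2-oxidofuran and rebuilt by one proton. The ring with its C4 CH2OH is the skeleton of 3-furanmethanol.
2. Disconnection 1: desilylation, then an enantioselective C3-to-C5 proton transfer in the achiral furan-2(3H)-one. That lactone comes from a C25 2,3-disubstituted furan by C5–H borylation, boronate oxidation and kinetic deconjugation.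
3. Disconnection 2: a Wittig cut of the Z C(CH2OSi)=CH olefin into a C18 α-silyloxy ketone and a C7 2-(furan-2-yl)ethyl phosphonium salt.
4. Disconnection 3: the ketone comes from 12-silyloxyfarnesyl bromide (farnesol, SeO2) and the hydrazone of silyloxyacetone. The salt comes from C2-lithiated 3-furanmethanol and a protected 2-bromoethanol.
5. Ring order: no ring is closed at any stage. The single ring is bought as a furan, oxygenated at C5 and dearomatised to the furanone.

Key step: step 18

Assumption: the target SMILES corresponds to (R) at C5, and the sense of induction on this β-substituted substrate cannot be predicted with certainty. The route is therefore written with either quinidine-derived 9-O-(phenanthren-9-yl)cupreidine or quinine-derived 9-O-(phenanthren-9-yl)cupreine (both C33H30N2O2, stereochemistry not shown, Oc1ccc2nccc(C(C3CC4CCN3CC4C=C)Oc3cc4ccccc4c4ccccc34)c2c1). A trial run shows which pseudoenantiomer leads to the (R)-lactone.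

**Fragment A: C15 bromide**

Step 1
Reactants: 1 (2E,6E)-farnesol
Product: 2 (2E,6E)-farnesyl acetate
Conditions: Ac2O, pyridine, 4-(dimethylamino)pyridine (cat.), CH2Cl2, 0 °C to rt
Reagents that add atoms: acetic anhydride, CC(=O)OC(C)=O
Why: Routine nucleophile-catalysed O-acetylation masks the C1 alcohol and makes the C2=C3 olefin the least electron-rich of the three, which helps the site selectivity of the next step.

Step 2
Reactants: 2 (2E,6E)-farnesyl acetate
Product: 3 (2E,6E,10E)-12-hydroxyfarnesyl acetate
Conditions: SeO2 (cat.), t-BuOOH, salicylic acid (cat.), CH2Cl2, 0 °C to rt, stopped before full conversion; then NaBH4, MeOH, 0 °C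
Reagents that add atoms: tert-butyl hydroperoxide, CC(C)(C)OO (oxygen relayed through the SeO2 catalyst, O=[Se]=O)
Why: The Riley allylic oxidation (ene reaction, then [2,3]-sigmatropic shift) should pick the terminal, most electron-rich trisubstituted olefin and hydroxylate the methyl group trans to the chain, giving the E allylic alcohol, and the borohydride treatment returns over-oxidised material to the alcohol.

Step 3
Reactants: 3 (2E,6E,10E)-12-hydroxyfarnesyl acetate
Product: 4 (2E,6E,10E)-12-(tert-butyldimethylsilyloxy)farnesyl acetate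
Conditions: TBSCl, imidazole, DMF, 0 °C to rt
Reagents that add atoms: tert-butyldimethylsilyl chloride, CC(C)(C)[Si](C)(C)Cl
Why: This is a standard silylation of a primary allylic alcohol, and the TBS ether should survive methanolysis, bromide, azaenolate, ylide and amide bases until the last step.

Step 4
Reactants: 4 (2E,6E,10E)-12-(tert-butyldimethylsilyloxy)farnesyl acetate
Product: 5 (2E,6E,10E)-12-(tert-butyldimethylsilyloxy)farnesol
Conditions: K2CO3 (cat.), MeOH, rt
Reagents that add atoms: none
Why: Base-catalysed transesterification removes the acetate and leaves the silyl ether and the olefin geometries alone.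

Step 5
Reactants: 5 (2E,6E,10E)-12-(tert-butyldimethylsilyloxy)farnesol
Product: 7 (2E,6E,10E)-12-(tert-butyldimethylsilyloxy)farnesyl bromide, via allylic mesylate 6 (not isolated)
Conditions: MsCl, Et3N, THF, −45 °C; then LiBr in THF, −45 to 0 °C
Reagents that add atoms: lithium bromide, [Li+].[Br-]; methanesulfonyl chloride, CS(=O)(=O)Cl (atoms kept only in 6)
Why: Direct SN2 displacement of the cold, in situ formed allylic mesylate by bromide should keep the E geometry and avoid allylic transposition.

**Fragment A continued: C18 ketone**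

Step 6
Reactants: 8 1-(tert-butyldimethylsilyloxy)propan-2-one
Product: 9 1-(tert-butyldimethylsilyloxy)propan-2-one N,N-dimethylhydrazone
Conditions: Me2NNH2, MgSO4, Et2O, rt
Reagents that add atoms: N,N-dimethylhydrazine, CN(C)N
Why: Condensation of an unhindered ketone with the hydrazine gives a hydrazone that can be metalated cleanly without self-condensation.

Step 7
Reactants: 9 1-(tert-butyldimethylsilyloxy)propan-2-one N,N-dimethylhydrazone; 7 (2E,6E,10E)-12-(tert-butyldimethylsilyloxy)farnesyl bromide
Product: 11 N,N-dimethylhydrazone of the C18 α-silyloxy ketone, via lithium azaenolate 10 (not isolated)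
Conditions: LiN(i-Pr)2 (LDA), THF, −78 to −20 °C; then 7, −78 to 0 °C
Reagents that add atoms: none
Why: Kinetic metalation of a dimethylhydrazone takes the unhindered methyl group rather than the CH2 that is shielded by the silyl group and disfavoured by the oxygen lone pairs, and the azaenolate should alkylate the allylic bromide at carbon by SN2 (hydrazone alkylation).

Step 8
Reactants: 11 N,N-dimethylhydrazone of the C18 α-silyloxy ketone
Product: 12 (5E,9E,13E)-1,15-bis(tert-butyldimethylsilyloxy)-6,10,14-trimethylpentadeca-5,9,13-trien-2-one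
Conditions: sat. aq. oxalic acid, Et2O, rt (two phases)
Reagents that add atoms: water, O
Why: Two-phase hydrazone hydrolysis pulls the protonated hydrazine into the water layer and is mild enough for primary TBS ethers and trisubstituted olefins.

**Fragment B: C7 furan phosphonium salt**

Step 9
Reactants: 13 3-furanmethanol; 14 (2-bromoethoxy)(tert-butyl)dimethylsilane
Product: 16 {2-[2-(tert-butyldimethylsilyloxy)ethyl]furan-3-yl}methanol, via dilithiated furanmethanol 15 (not isolated)
Conditions: n-BuLi (2.2 equiv), THF, −78 to 0 °C; then 14, DMPU, −78 °C to rt; aq. quench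
Reagents that add atoms: none
Why: The lithium alkoxide directs the second equivalent of n-BuLi to the neighbouring α C2–H (directed lithiation), and the furyl carbanion, far more nucleophilic than the alkoxide, should displace the primary bromide by SN2 with help from DMPU.

Step 10
Reactants: 16 {2-[2-(tert-butyldimethylsilyloxy)ethyl]furan-3-yl}methanol
Product: 17 2-[2-(tert-butyldimethylsilyloxy)ethyl]-3-(triisopropylsilyloxymethyl)furan
Conditions: TIPSCl, imidazole, DMF, rt
Reagents that add atoms: triisopropylsilyl chloride, CC(C)[Si](Cl)(C(C)C)C(C)C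
Why: Silylation of the remaining primary alcohol with the bulkier group creates the difference in lability that the next step uses.

Step 11
Reactants: 17 2-[2-(tert-butyldimethylsilyloxy)ethyl]-3-(triisopropylsilyloxymethyl)furan
Product: 18 2-[3-(triisopropylsilyloxymethyl)furan-2-yl]ethanol
Conditions: pyridinium p-toluenesulfonate (cat.), MeOH, 0 °C to rt
Reagents that add atoms: none
Why: Under mild acid catalysis a primary TBS ether is solvolysed much faster than a primary TIPS ether, and this weak acid should not harm the furan or ionise the furylmethyl ether.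

Step 12
Reactants: 18 2-[3-(triisopropylsilyloxymethyl)furan-2-yl]ethanol
Product: 19 2-(2-iodoethyl)-3-(triisopropylsilyloxymethyl)furan
Conditions: I2, PPh3, imidazole, CH2Cl2, 0 °C to rt
Reagents that add atoms: iodine, [I][I]
Why: The Appel-type iodination through the alkoxyphosphonium salt is fast and essentially neutral for a primary alcohol.

Step 13
Reactants: 19 2-(2-iodoethyl)-3-(triisopropylsilyloxymethyl)furan
Product: 20 {2-[3-(triisopropylsilyloxymethyl)furan-2-yl]ethyl}triphenylphosphonium iodide
Conditions: PPh3, MeCN, 80 °C, dark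
Reagents that add atoms: triphenylphosphine, c1ccc(cc1)P(c1ccccc1)c1ccccc1
Why: This is a plain SN2 quaternisation of the phosphine by a primary iodide.

**Union and end game**

Step 14
Reactants: 20 {2-[3-(triisopropylsilyloxymethyl)furan-2-yl]ethyl}triphenylphosphonium iodide; 12 (5E,9E,13E)-1,15-bis(tert-butyldimethylsilyloxy)-6,10,14-trimethylpentadeca-5,9,13-trien-2-one
Product: 22 2-[(2Z,6E,10E,14E)-16-(tert-butyldimethylsilyloxy)-3-(tert-butyldimethylsilyloxymethyl)-7,11,15-trimethylhexadeca-2,6,10,14-tetraen-1-yl]-3-(triisopropylsilyloxymethyl)furan, via phosphonium ylide 21 (not isolated)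
Conditions: 20 (1.5 equiv), KN(SiMe3)2 (1.4 equiv), THF, −78 °C; then 12, −78 to 0 °C
Reagents that add atoms: none
Why: A lithium-free Wittig reaction of a non-stabilised ylide with an α-alkoxy ketone is kinetically controlled and is known to place the ylide carbon cis to the CH2OSi arm, which is the Z olefin required, while the small deficit of base relative to 20 leaves nothing to move the skipped furan–CH2–CH= unit into conjugation.

Step 15
Reactants: 22 C25 2,3-disubstituted furan
Product: 23 the 5-(4,4,5,5-tetramethyl-1,3,2-dioxaborolan-2-yl) derivative of furan 22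
Conditions: [Ir(OMe)(cod)]2 (cod = 1,5-cyclooctadiene, 1.5 mol %), 4,4'-di-tert-butyl-2,2'-bipyridine (3 mol %), B2pin2, hexane, rt
Reagents that add atoms: bis(pinacolato)diboron, CC1(C)OB(OC1(C)C)B1OC(C)(C)C(C)(C)O1
Why: Iridium-catalysed C–H borylation of furans goes to a free α position, and C5–H is the only one left and has just C4–H beside it, while trisubstituted olefins and silyl ethers are poor partners for this catalyst at rt.

Step 16
Reactants: 23 furan-5-yl pinacol boronate
Product: 25 racemic 5-(C20 side chain of 22)-4-(triisopropylsilyloxymethyl)furan-2(5H)-one, via 2-hydroxyfuran tautomer 24 (not isolated)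
Conditions: 30 % aq. H2O2, pH 7 phosphate buffer, THF, 0 °C; crude product then Et3N (cat.), CH2Cl2, rt
Reagents that add atoms: hydrogen peroxide, OO
Why: In this boronate oxidation hydroperoxide adds to boron and the furyl group migrates to oxygen, hydrolysis frees the 2-hydroxyfuran, which tautomerises at once, and a trace of Et3N funnels both lactone tautomers into the more stable conjugated one, a single storable racemate that also serves as reference for the enantiomer assay.

Step 17
Reactants: 25 racemic conjugated butenolide
Product: 27 achiral 5-(C20 side chain of 22)-4-(triisopropylsilyloxymethyl)furan-2(3H)-one, via lithium 2-oxidofuran 26 (not isolated)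
Conditions: LiN(SiMe3)2 (1.1 equiv), THF, −78 °C; cannulated into AcOH (5 equiv) in THF, −78 °C; cold pH 5 buffer work-up, fast chromatography
Reagents that add atoms: none
Why: Removal of C5–H gives the aromatic lithium oxidofuran, which like other lithium dienolates is protonated kinetically at the α carbon C3 (deconjugative protonation), the feebly basic HN(SiMe3)2 should not catalyse the return, and any reconjugated material is simply 25, which is separated and recycled.

Step 18
Reactants: 27 achiral furan-2(3H)-one
Product: 28 (R)-5-(C20 side chain of 22)-4-(triisopropylsilyloxymethyl)furan-2(5H)-one (tris-silyl ether of hippolide F)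
Conditions: 9-O-(phenanthren-9-yl)cupreidine or 9-O-(phenanthren-9-yl)cupreine (10 mol %, the pseudoenantiomer that delivers 5R), CH2Cl2, −20 °C, argon
Reagents that add atoms: none
Why: The quinuclidine nitrogen of the bifunctional catalyst takes one of the acidic C3 protons of 27 and produces the same flat, aromatic 2-oxidofuran anion as in 26, now held in a contact ion pair by the quinuclidinium N–H and the 6'-OH; the ammonium then hands the proton to C5, so a C3–H bond is lost, the C5–H bond is made and the ring double bond moves from C4=C5 to C3=C4. The closest known reaction type is the cinchona-alkaloid-catalysed enantioselective olefin isomerisation of γ-alkyl β,γ-unsaturated butenolides by proton-transfer catalysis, of which 27 is a β-substituted member. No ring is closed, and the furan-derived ring only changes into the 2(5H)-furanone. The new C5 centre (R) is set by the catalyst alone, since the anion is planar and achiral and the chiral ion pair offers only one of its faces to the N–H proton; the contrast between the C5 chain with the bulky C4 CH2OTIPS group on one edge and the ring oxygen on the other fixes how the anion sits in the pocket. γ over α protonation is secured thermodynamically, because α protonation merely regenerates 27 whereas γ protonation gives the conjugated lactone, and the configuration should hold because C5–H of 28 is kinetically far less acidic toward a tertiary amine than the C3 protons of 27 at this temperature. The skipped chain olefins, the CH2 between C5 and the Z olefin and the three silyl ethers should be untouched by so weak a base.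

Step 19
Reactants: 28 tris-silyl ether of hippolide F
Product: 29 hippolide F
Conditions: HF·pyridine, pyridine, THF, 0 °C to rt
Reagents that add atoms: none
Why: Fluoride-driven cleavage of all three Si–O bonds in an acidic, pyridine-buffered medium avoids any base able to remove C5–H, so the configuration should be retained, and the C4 CH2OH lies trans to C2 across C3=C4 and cannot translactonise.

**Compound list**
1 | (2E,6E)-farnesol | CC(C)=CCC/C(C)=C/CC/C(C)=C/CO | starting material
2 | (2E,6E)-farnesyl acetate | CC(C)=CCC/C(C)=C/CC/C(C)=C/COC(C)=O | intermediate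
3 | (2E,6E,10E)-12-hydroxyfarnesyl acetate | C/C(=C\CC/C(C)=C/CC/C(C)=C/COC(C)=O)CO | intermediate
4 | (2E,6E,10E)-12-(tert-butyldimethylsilyloxy)farnesyl acetate | C/C(=C\CC/C(C)=C/CC/C(C)=C/COC(C)=O)CO[Si](C)(C)C(C)(C)C | intermediate
5 | (2E,6E,10E)-12-(tert-butyldimethylsilyloxy)farnesol | C/C(=C\CC/C(C)=C/CC/C(C)=C/CO)CO[Si](C)(C)C(C)(C)C | intermediate
6 | allylic mesylate of 5 | C/C(=C\CC/C(C)=C/CC/C(C)=C/COS(C)(=O)=O)CO[Si](C)(C)C(C)(C)C | intermediate (not isolated)
7 | (2E,6E,10E)-12-(tert-butyldimethylsilyloxy)farnesyl bromide | C/C(=C\CC/C(C)=C/CC/C(C)=C/CBr)CO[Si](C)(C)C(C)(C)C | intermediate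
8 | 1-(tert-butyldimethylsilyloxy)propan-2-one | CC(=O)CO[Si](C)(C)C(C)(C)C | starting material
9 | N,N-dimethylhydrazone of 8 | CC(CO[Si](C)(C)C(C)(C)C)=NN(C)C | intermediate
10 | lithium azaenolate of 9, metalated at the methyl carbon | [Li+].C=C(CO[Si](C)(C)C(C)(C)C)[N-]N(C)C | intermediate (not isolated)
11 | N,N-dimethylhydrazone of ketone 12 | C/C(=C\CC/C(C)=C/CC/C(C)=C/CCC(CO[Si](C)(C)C(C)(C)C)=NN(C)C)CO[Si](C)(C)C(C)(C)C | intermediate
12 | (5E,9E,13E)-1,15-bis(tert-butyldimethylsilyloxy)-6,10,14-trimethylpentadeca-5,9,13-trien-2-one | C/C(=C\CC/C(C)=C/CC/C(C)=C/CCC(=O)CO[Si](C)(C)C(C)(C)C)CO[Si](C)(C)C(C)(C)C | intermediate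
13 | 3-furanmethanol | OCc1ccoc1 | starting material
14 | (2-bromoethoxy)(tert-butyl)dimethylsilane | BrCCO[Si](C)(C)C(C)(C)C | starting material
15 | 2-lithio-3-(lithiooxymethyl)furan | [Li]OCc1ccoc1[Li] | intermediate (not isolated)
16 | {2-[2-(tert-butyldimethylsilyloxy)ethyl]furan-3-yl}methanol | OCc1ccoc1CCO[Si](C)(C)C(C)(C)C | intermediate
17 | 2-[2-(tert-butyldimethylsilyloxy)ethyl]-3-(triisopropylsilyloxymethyl)furan | CC(C)[Si](OCc1ccoc1CCO[Si](C)(C)C(C)(C)C)(C(C)C)C(C)C | intermediate
18 | 2-[3-(triisopropylsilyloxymethyl)furan-2-yl]ethanol | CC(C)[Si](OCc1ccoc1CCO)(C(C)C)C(C)C | intermediate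
19 | 2-(2-iodoethyl)-3-(triisopropylsilyloxymethyl)furan | CC(C)[Si](OCc1ccoc1CCI)(C(C)C)C(C)C | intermediate
20 | {2-[3-(triisopropylsilyloxymethyl)furan-2-yl]ethyl}triphenylphosphonium iodide | CC(C)[Si](OCc1ccoc1CC[P+](c1ccccc1)(c1ccccc1)c1ccccc1)(C(C)C)C(C)C.[I-] | intermediate
21 | ylide of 20 | CC(C)[Si](OCc1ccoc1CC=P(c1ccccc1)(c1ccccc1)c1ccccc1)(C(C)C)C(C)C | intermediate (not isolated)
22 | C25 furan: 2-[(2Z,6E,10E,14E)-16-(TBS-oxy)-3-(TBS-oxymethyl)-7,11,15-trimethylhexadeca-2,6,10,14-tetraen-1-yl]-3-(TIPS-oxymethyl)furan | C/C(=C\CC/C(C)=C/CC/C(C)=C/CC/C(=C/Cc1occc1CO[Si](C(C)C)(C(C)C)C(C)C)CO[Si](C)(C)C(C)(C)C)CO[Si](C)(C)C(C)(C)C | intermediate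
23 | 5-(pinacolatoboryl) derivative of 22 | C/C(=C\CC/C(C)=C/CC/C(C)=C/CC/C(=C/Cc1oc(B2OC(C)(C)C(C)(C)O2)cc1CO[Si](C(C)C)(C(C)C)C(C)C)CO[Si](C)(C)C(C)(C)C)CO[Si](C)(C)C(C)(C)C | intermediate
24 | 5-(C20 side chain)-4-(TIPS-oxymethyl)furan-2-ol | C/C(=C\CC/C(C)=C/CC/C(C)=C/CC/C(=C/Cc1oc(O)cc1CO[Si](C(C)C)(C(C)C)C(C)C)CO[Si](C)(C)C(C)(C)C)CO[Si](C)(C)C(C)(C)C | intermediate (not isolated)
25 | racemic 5-(C20 side chain)-4-(TIPS-oxymethyl)furan-2(5H)-one | C/C(=C\CC/C(C)=C/CC/C(C)=C/CC/C(=C/CC1OC(=O)C=C1CO[Si](C(C)C)(C(C)C)C(C)C)CO[Si](C)(C)C(C)(C)C)CO[Si](C)(C)C(C)(C)C | intermediate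
26 | lithium 5-(C20 side chain)-4-(TIPS-oxymethyl)furan-2-olate | [Li+].C/C(=C\CC/C(C)=C/CC/C(C)=C/CC/C(=C/Cc1oc([O-])cc1CO[Si](C(C)C)(C(C)C)C(C)C)CO[Si](C)(C)C(C)(C)C)CO[Si](C)(C)C(C)(C)C | intermediate (not isolated)
27 | achiral 5-(C20 side chain)-4-(TIPS-oxymethyl)furan-2(3H)-one | C/C(=C\CC/C(C)=C/CC/C(C)=C/CC/C(=C/CC1=C(CO[Si](C(C)C)(C(C)C)C(C)C)CC(=O)O1)CO[Si](C)(C)C(C)(C)C)CO[Si](C)(C)C(C)(C)C | intermediate
28 | (R)-5-(C20 side chain)-4-(TIPS-oxymethyl)furan-2(5H)-one | C/C(=C\CC/C(C)=C/CC/C(C)=C/CC/C(=C/C[C@H]1OC(=O)C=C1CO[Si](C(C)C)(C(C)C)C(C)C)CO[Si](C)(C)C(C)(C)C)CO[Si](C)(C)C(C)(C)C | intermediate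
29 | hippolide F | C/C(=C\CC/C(C)=C/CC/C(C)=C/CC/C(=C/C[C@H]1OC(=O)C=C1CO)CO)CO | target

**Count**
Total steps: 19. Longest linear sequence: 13 steps from farnesol (steps 1–5, 7, 8, 14–19).

**Three steps most likely to fail**

Step 18.
- Risk: poor facial selectivity in the proton delivery, slow turnover because of the tetrasubstituted enol-ester bond and the bulky C4 group, or erosion of enantiopurity by reversible γ-deprotonation.
- Fallback, from 25 and back at 28: resolution with recycling in place of asymmetric catalysis.
  - Racemate 25 is separated by preparative chromatography on a polysaccharide-type chiral stationary phase (supercritical CO2 with i-PrOH) into 28 and the unwanted (S)-lactone F1.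
  - F1 is stirred with catalytic 1,8-diazabicyclo[5.4.0]undec-7-ene in CH2Cl2, which racemises it through the planar oxidofuran back to 25, and it is injected again.
  - All material should converge on 28, and steps 17 and 18 are then not needed.

Step 14.
- Risk: loss of PPh3 from the salt or ylide by β-elimination through the furylic CH2, enolisation of the ketone, or insufficient cis selectivity.
- Fallback, from 19 and back at 22: a stepwise Horner–Wittig olefination, in which the geometry comes from separating diastereomers followed by a stereospecific syn elimination.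
  - Iodide 19 is alkylated with Ph2P(O)H and KN(SiMe3)2 in THF at 0 °C (Michaelis–Becker reaction) to give the furylethyl diphenylphosphine oxide F2. This group is no leaving group for β-elimination.
  - n-BuLi in THF at −78 °C gives the α-lithio phosphine oxide F3, which is added to ketone 12 and quenched cold.
  - The two racemic adducts are separated on silica. The β-hydroxy phosphine oxide F4, drawn with the relative configuration that eclipses CH2-furyl with CH2OTBS when P and O are syn, is kept. The other β-hydroxy phosphine oxide diastereomer F5 is set aside.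
  - KH in THF at 0 °C then collapses F4 by syn elimination to geometrically pure 22.

Step 15.
- Risk: competing hydroboration or migration of the chain olefins by iridium hydride or boryl species, or sluggish turnover on the large substrate.
- Fallback, from 22 and back at 25, replacing steps 15 and 16: photooxygenation followed by reduction.
  - Furan 22 is irradiated under O2 with 5,10,15,20-tetraphenylporphyrin as sensitiser and i-Pr2NEt in CH2Cl2 at −78 °C. At this temperature the furan should outrun the trisubstituted olefins toward singlet oxygen.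
  - The [4+2] adduct, the bicyclic endoperoxide F6, loses its bridgehead C–H proton (Kornblum–DeLaMare fragmentation) and gives the racemic 5-hydroxy-5-alkylbutenolide F7. Its carbonyl sits on the former C5–H carbon.
  - NaBH4 in EtOH at 0 °C reduces F7 through its ring-opened keto-acid form, and mild acidification closes the lactone to 25.

**Further compounds**
F1 | step 18 | (S)-5-(C20 side chain)-4-(TIPS-oxymethyl)furan-2(5H)-one, enantiomer of 28 | C/C(=C\CC/C(C)=C/CC/C(C)=C/CC/C(=C/C[C@@H]1OC(=O)C=C1CO[Si](C(C)C)(C(C)C)C(C)C)CO[Si](C)(C)C(C)(C)C)CO[Si](C)(C)C(C)(C)C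
F2 | step 14 | {2-[3-(triisopropylsilyloxymethyl)furan-2-yl]ethyl}diphenylphosphine oxide | CC(C)[Si](OCc1ccoc1CCP(=O)(c1ccccc1)c1ccccc1)(C(C)C)C(C)C
F3 | step 14 | α-lithio derivative of F2 | CC(C)[Si](OCc1ccoc1CC([Li])P(=O)(c1ccccc1)c1ccccc1)(C(C)C)C(C)C
F4 | step 14 | racemic β-hydroxy phosphine oxide, relative configuration shown, leading to the Z olefin | C/C(=C\CC/C(C)=C/CC/C(C)=C/CC[C@](O)(CO[Si](C)(C)C(C)(C)C)[C@H](P(=O)(c1ccccc1)c1ccccc1)Cc1occc1CO[Si](C(C)C)(C(C)C)C(C)C)CO[Si](C)(C)C(C)(C)C
F5 | step 14 | racemic β-hydroxy phosphine oxide, the other diastereomer | C/C(=C\CC/C(C)=C/CC/C(C)=C/CC[C@@](O)(CO[Si](C)(C)C(C)(C)C)[C@H](P(=O)(c1ccccc1)c1ccccc1)Cc1occc1CO[Si](C(C)C)(C(C)C)C(C)C)CO[Si](C)(C)C(C)(C)C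
F6 | step 15 | racemic furan endoperoxide (2,3,7-trioxabicyclo[2.2.1]hept-5-ene) of 22 | C/C(=C\CC/C(C)=C/CC/C(C)=C/CC/C(=C/CC12OOC(O1)C=C2CO[Si](C(C)C)(C(C)C)C(C)C)CO[Si](C)(C)C(C)(C)C)CO[Si](C)(C)C(C)(C)C
F7 | step 15 | racemic 5-hydroxy-5-(C20 side chain)-4-(TIPS-oxymethyl)furan-2(5H)-one | C/C(=C\CC/C(C)=C/CC/C(C)=C/CC/C(=C/CC1(O)OC(=O)C=C1CO[Si](C(C)C)(C(C)C)C(C)C)CO[Si](C)(C)C(C)(C)C)CO[Si](C)(C)C(C)(C)C
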